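**Retrosynthetic overview**
- Target ⇒ caffeic acid + the C-1 epimeric allylic alcohol (invertive Mitsunobu) ⇒ enone (CBS reduction) ⇒ saturated bicyclic ketone (IBX dehydrogenation).
- Key disconnection: the bicyclic ketone ⇒ one open-chain (Z)-1,6-enyne that carries a silyl enol ether. Both C–C bonds to the tetrasubstituted alkene are made in a single gold-catalysed cascade.
- Ring order within that operation: ring A (methylenecyclopentane, 5-exo-dig) closes first, ring B (cyclohexanone, enol ether capture of the tertiary cation) second. Anti addition across the Z alkene gives the (S,S) pair of quaternary centres; the chiral ligand sets the absolute sense.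
- Open chain ⇒ (Z)-2,5-diiodo-3-methylpent-2-ene (but-2-yne + a C2 unit via a zirconacyclopentene) + an alkynyl zinc arm (Negishi) + 3-methylpentane-2,4-dione (alkylation/deacetylation).

Assumptions: (5-chloropent-1-yn-1-yl)trimethylsilane is bought as a catalogue compound. The ligand enantiomer that leads to the (S,S) series in step 5 must be fixed by experiment. C-3 of the open-chain ketone and C-2 of the cyclised ketone are stereorandom and are erased in step 6.

**Step 1**
Reactants: 1 but-2-yne; 2 ethylmagnesium bromide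
Product: 6 (Z)-2,5-diiodo-3-methylpent-2-ene, via diethylzirconocene 3 (not isolated), via zirconocene ethylene complex 4 (not isolated), via zirconacyclopentene 5 (not isolated)
Conditions: (C5H5)2ZrCl2 (1.0 equiv), EtMgBr (2.0 equiv), THF, −78 → 0 °C; but-2-yne (1.0 equiv), 0 °C → rt; I2 (2.5 equiv), 0 °C → rt
Reagents that add atoms: iodine (I2), SMILES II
Why: Negishi–Takahashi zirconacyclopentene formation (ethylene from β-hydrogen abstraction in (C5H5)2ZrEt2 couples with the alkyne) followed by iodinolysis of both C–Zr bonds with retention, so the vinyl iodide and the iodoethyl arm are locked cis (Z) by the metallacycle.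

**Step 2**
Reactants: 6 (Z)-2,5-diiodo-3-methylpent-2-ene; 7 (5-chloropent-1-yn-1-yl)trimethylsilane
Product: 10 (Z)-(9-iodo-6,7-dimethylnon-6-en-1-yn-1-yl)trimethylsilane, via Grignard reagent 8 (not isolated), via alkylzinc chloride 9 (not isolated)
Conditions: 7, Mg, THF, reflux; ZnCl2 (1.1 equiv), 0 °C → rt; then 6, Pd(dppf)Cl2 (3 mol %), THF, rt → 40 °C
Reagents that add atoms: none
Why: Negishi sp3–sp2 coupling in which zerovalent palladium inserts only into the vinyl C–I bond (the primary alkyl iodide is inert to this catalyst and to RZnCl) and couples with retention of the Z geometry.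

**Step 3**
Reactants: 10 (Z)-(9-iodo-6,7-dimethylnon-6-en-1-yn-1-yl)trimethylsilane; 11 3-methylpentane-2,4-dione
Product: 14 (Z)-3,6,7-trimethyldodec-6-en-11-yn-2-one, via terminal alkyne iodide 12 (not isolated), via alkylated dione 13 (not isolated)
Conditions: 11 (1.5 equiv), K2CO3 (2 equiv), EtOH, reflux, 16 h
Reagents that add atoms: none
Why: One-pot Boatman–Hauser methyl ketone synthesis (SN2 C-alkylation of the diketone enolate by the primary iodide, then retro-Claisen deacetylation of the non-enolisable dione by ethoxide), while the same basic ethanol cleaves the alkynyl C–Si bond.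

**Step 4**
Reactants: 14 (Z)-3,6,7-trimethyldodec-6-en-11-yn-2-one
Product: 15 tert-butyl(dimethyl){[(6Z)-3,6,7-trimethyldodeca-1,6-dien-11-yn-2-yl]oxy}silane
Conditions: TBSOTf (1.2 equiv), Et3N (2 equiv), CH2Cl2, −78 → 0 °C
Reagents that add atoms: tert-butyldimethylsilyl trifluoromethanesulfonate, SMILES CC(C)(C)[Si](C)(C)OS(=O)(=O)C(F)(F)F
Why: Soft enolisation in which Et3N deprotonates the unhindered methyl group of the O-silylated ketone to give the terminal (kinetic) silyl enol ether, and the terminal alkyne is not silylated in the absence of a zinc salt.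

**Step 5**
Reactants: 15 tert-butyl(dimethyl){[(6Z)-3,6,7-trimethyldodeca-1,6-dien-11-yn-2-yl]oxy}silane
Product: 16 (5S)-2,5-dimethyl-5-[(1S)-1-methyl-2-methylidenecyclopentyl]cyclohexan-1-one (C-2 epimers)
Conditions: DTBM-SEGPHOS(AuCl)2 (3 mol %, ligand enantiomer that leads to 16), AgSbF6 (6 mol %), i-PrOH (1.2 equiv), CH2Cl2, −30 → 0 °C
Reagents that add atoms: none
Why: Proposed new method: the cationic monovalent gold complex activates the terminal alkyne, the proximal carbon of the Z tetrasubstituted alkene attacks its internal carbon (5-exo-dig, ring A), and the silyl enol ether captures the developing tertiary cation at the distal alkene carbon from the opposite face through a chair-like six-membered transition state (ring B); silyl transfer to i-PrOH then releases the proton for protodeauration to the exocyclic methylene, so anti addition across the Z alkene fixes the like (S,S) relation of the two quaternary centres and the chiral digold ligand selects the alkene face; the closest known reaction types are the stereospecific gold-catalysed alkoxycyclisation and alkyne-initiated polyene cyclisation of 1,6-enynes with chiral bisphosphine digold complexes and the gold-catalysed carbocyclisation of silyl enol ethers onto alkynes.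

**Step 6**
Reactants: 16 (5S)-2,5-dimethyl-5-[(1S)-1-methyl-2-methylidenecyclopentyl]cyclohexan-1-one
Product: 17 (5S)-2,5-dimethyl-5-[(1S)-1-methyl-2-methylidenecyclopentyl]cyclohex-2-en-1-one
Conditions: IBX (2.5 equiv), DMSO/fluorobenzene 1:2, 70 °C
Reagents that add atoms: none
Why: Nicolaou IBX dehydrogenation through the enol, regiochemically forced because C-6 is flanked by the quaternary C-5 and has no β-hydrogen, so only the C-2/C-3 enone can form and both C-2 epimers converge.

**Step 7**
Reactants: 17 (5S)-2,5-dimethyl-5-[(1S)-1-methyl-2-methylidenecyclopentyl]cyclohex-2-en-1-one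
Product: 18 (1R,5S)-2,5-dimethyl-5-[(1S)-1-methyl-2-methylidenecyclopentyl]cyclohex-2-en-1-ol
Conditions: (S)-Me-CBS (20 mol %), catecholborane (1.5 equiv), toluene, −78 °C; then MeOH, aq. NaHCO3
Reagents that add atoms: none
Why: Corey–Bakshi–Shibata 1,2-reduction with the 2-methylalkenyl arm as the large group, so the (S) catalyst gives the (1R) carbinol (OH trans to the cyclopentyl group, hydride arriving anti to the axial C-5 methyl), and any minor enantiomer carried from step 5 becomes a separable diastereomer.

**Step 8**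
Reactants: 18 (1R,5S)-2,5-dimethyl-5-[(1S)-1-methyl-2-methylidenecyclopentyl]cyclohex-2-en-1-ol; 19 caffeic acid
Product: 20 (1S,5S)-2,5-dimethyl-5-[(1S)-1-methyl-2-methylidenecyclopentyl]cyclohex-2-en-1-yl (2E)-3-(3,4-dihydroxyphenyl)prop-2-enoate
Conditions: caffeic acid (1.5 equiv), PPh3 (1.5 equiv), DIAD (1.5 equiv), THF, 0 °C → rt
Reagents that add atoms: none
Why: Mitsunobu esterification with SN2 inversion at the allylic carbinol (1R → 1S, as in carveol inversions), chemoselective for the carboxylic acid over the far less acidic catechol hydroxyls so no protecting groups are needed.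

**Compound list**
1 | but-2-yne | CC#CC | starting material
2 | ethylmagnesium bromide | CC[Mg]Br | starting material
3 | diethylzirconocene, (C5H5)2Zr(C2H5)2 | CC[Zr+2]CC.c1cc[cH-]c1.c1cc[cH-]c1 | intermediate
4 | zirconocene ethylene complex, (C5H5)2Zr(C2H4) | C1C[Zr+2]1.c1cc[cH-]c1.c1cc[cH-]c1 | intermediate
5 | 1,1-bis(cyclopentadienyl)-2,3-dimethyl-1-zirconacyclopent-2-ene | CC1=C(C)CC[Zr+2]1.c1cc[cH-]c1.c1cc[cH-]c1 | intermediate
6 | (Z)-2,5-diiodo-3-methylpent-2-ene | I/C(C)=C(/C)CCI | intermediate
7 | (5-chloropent-1-yn-1-yl)trimethylsilane | C[Si](C)(C)C#CCCCCl | starting material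
8 | [5-(trimethylsilyl)pent-4-yn-1-yl]magnesium chloride | C[Si](C)(C)C#CCCC[Mg]Cl | intermediate
9 | [5-(trimethylsilyl)pent-4-yn-1-yl]zinc chloride | C[Si](C)(C)C#CCCC[Zn]Cl | intermediate
10 | (Z)-(9-iodo-6,7-dimethylnon-6-en-1-yn-1-yl)trimethylsilane | C[Si](C)(C)C#CCCC/C(C)=C(/C)CCI | intermediate
11 | 3-methylpentane-2,4-dione | CC(=O)C(C)C(C)=O | starting material
12 | (Z)-9-iodo-6,7-dimethylnon-6-en-1-yne | C#CCCC/C(C)=C(/C)CCI | intermediate
13 | 3-[(Z)-3,4-dimethylnon-3-en-8-yn-1-yl]-3-methylpentane-2,4-dione | C#CCCC/C(C)=C(/C)CCC(C)(C(C)=O)C(C)=O | intermediate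
14 | (Z)-3,6,7-trimethyldodec-6-en-11-yn-2-one (racemic at C-3) | C#CCCC/C(C)=C(/C)CCC(C)C(C)=O | intermediate
15 | tert-butyl(dimethyl){[(6Z)-3,6,7-trimethyldodeca-1,6-dien-11-yn-2-yl]oxy}silane | C#CCCC/C(C)=C(/C)CCC(C)C(=C)O[Si](C)(C)C(C)(C)C | intermediate
16 | (5S)-2,5-dimethyl-5-[(1S)-1-methyl-2-methylidenecyclopentyl]cyclohexan-1-one (C-2 epimers) | C=C1CCC[C@]1(C)[C@@]1(C)CCC(C)C(=O)C1 | intermediate
17 | (5S)-2,5-dimethyl-5-[(1S)-1-methyl-2-methylidenecyclopentyl]cyclohex-2-en-1-one | C=C1CCC[C@]1(C)[C@@]1(C)CC=C(C)C(=O)C1 | intermediate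
18 | (1R,5S)-2,5-dimethyl-5-[(1S)-1-methyl-2-methylidenecyclopentyl]cyclohex-2-en-1-ol | C=C1CCC[C@]1(C)[C@@]1(C)CC=C(C)[C@H](O)C1 | intermediate
19 | caffeic acid, (2E)-3-(3,4-dihydroxyphenyl)prop-2-enoic acid | OC(=O)/C=C/c1ccc(O)c(O)c1 | starting material
20 | (1S,5S)-2,5-dimethyl-5-[(1S)-1-methyl-2-methylidenecyclopentyl]cyclohex-2-en-1-yl (2E)-3-(3,4-dihydroxyphenyl)prop-2-enoate | C=C1CCC[C@]1(C)[C@@]1(C)CC=C(C)[C@@H](OC(=O)/C=C/c2ccc(O)c(O)c2)C1 | target

**Step count**
Total steps: 8. Longest linear sequence: 8 (but-2-yne → 20).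

**Steps most likely to fail, with fallbacks**

Step 5 (the cascade may give low ee, or the bulky chiral complex may not turn over on the tetrasubstituted alkene). The fallback sets out from 15 and rejoins the route at 18, taking the absolute configuration from a reagent-controlled reduction instead of from the gold ligand. Compound 15 is cyclised with the smaller achiral catalyst (JohnPhos)Au(MeCN)SbF6 (i-PrOH, CH2Cl2) to the racemic ketone, that is 16 together with (5R)-2,5-dimethyl-5-[(1R)-1-methyl-2-methylidenecyclopentyl]cyclohexan-1-one F1. IBX then gives 17 together with (5R)-2,5-dimethyl-5-[(1R)-1-methyl-2-methylidenecyclopentyl]cyclohex-2-en-1-one F2. Reduction of this racemate with (S)-Me-CBS/catecholborane sets C-1 as R in both enantiomers, giving 18 (trans) and the cis diastereomer (1R,5R)-2,5-dimethyl-5-[(1R)-1-methyl-2-methylidenecyclopentyl]cyclohex-2-en-1-ol F3. The two are separated on silica and the ee of 18 is checked by chiral HPLC.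

Step 3 (C-alkylation of a hindered diketone by a homoallylic iodide; O-alkylation and E2 compete). The fallback sets out from 10 and rejoins the route at 14 by an acetoacetic ester sequence. The sodium enolate of ethyl 2-methylacetoacetate (NaH, DMF, 50 °C) is alkylated with 10 to give ethyl (5Z)-2-acetyl-2,5,6-trimethyl-11-(trimethylsilyl)undec-5-en-10-ynoate F4. Krapcho dealkoxycarbonylation (LiCl, wet DMSO, 150 °C) gives (6Z)-3,6,7-trimethyl-12-(trimethylsilyl)dodec-6-en-11-yn-2-one F5, and K2CO3/MeOH at rt removes the silyl group to give 14.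

Step 8 (Mitsunobu on a pseudoaxial allylic alcohol with a free catechol acid; SN2′, elimination or phenol alkylation may intrude). The fallback sets out from 17 and rejoins the route at 20, acylating with retention and building the cinnamate C=C last. Compound 17 is reduced with (R)-Me-CBS/catecholborane to (1S,5S)-2,5-dimethyl-5-[(1S)-1-methyl-2-methylidenecyclopentyl]cyclohex-2-en-1-ol F6, which already has the target configuration at C-1. Heating with Meldrum's acid (toluene, 100 °C) gives the malonic half ester 3-{[(1S,5S)-2,5-dimethyl-5-[(1S)-1-methyl-2-methylidenecyclopentyl]cyclohex-2-en-1-yl]oxy}-3-oxopropanoic acid F7. Knoevenagel–Doebner condensation with 3,4-dihydroxybenzaldehyde (pyridine, cat. piperidine, 60 °C) decarboxylates to the E caffeate 20 without protecting groups.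

**Further compounds**
F1 | step 5 | (5R)-2,5-dimethyl-5-[(1R)-1-methyl-2-methylidenecyclopentyl]cyclohexan-1-one | C=C1CCC[C@@]1(C)[C@]1(C)CCC(C)C(=O)C1
F2 | step 5 | (5R)-2,5-dimethyl-5-[(1R)-1-methyl-2-methylidenecyclopentyl]cyclohex-2-en-1-one | C=C1CCC[C@@]1(C)[C@]1(C)CC=C(C)C(=O)C1
F3 | step 5 | (1R,5R)-2,5-dimethyl-5-[(1R)-1-methyl-2-methylidenecyclopentyl]cyclohex-2-en-1-ol | C=C1CCC[C@@]1(C)[C@]1(C)CC=C(C)[C@H](O)C1
F4 | step 3 | ethyl (5Z)-2-acetyl-2,5,6-trimethyl-11-(trimethylsilyl)undec-5-en-10-ynoate | C[Si](C)(C)C#CCCC/C(C)=C(/C)CCC(C)(C(C)=O)C(=O)OCC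
F5 | step 3 | (6Z)-3,6,7-trimethyl-12-(trimethylsilyl)dodec-6-en-11-yn-2-one | C[Si](C)(C)C#CCCC/C(C)=C(/C)CCC(C)C(C)=O
F6 | step 8 | (1S,5S)-2,5-dimethyl-5-[(1S)-1-methyl-2-methylidenecyclopentyl]cyclohex-2-en-1-ol | C=C1CCC[C@]1(C)[C@@]1(C)CC=C(C)[C@@H](O)C1
F7 | step 8 | 3-{[(1S,5S)-2,5-dimethyl-5-[(1S)-1-methyl-2-methylidenecyclopentyl]cyclohex-2-en-1-yl]oxy}-3-oxopropanoic acid | C=C1CCC[C@]1(C)[C@@]1(C)CC=C(C)[C@@H](OC(=O)CC(O)=O)C1
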